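## Retrosynthetic overview

1. The Δ2 enone comes last (Saegusa–Ito on the C1 ketone); the O7 tiglate and trans O9 alcohol come from an Evans–Tishchenko reduction of a 7‑hydroxy‑9‑ketone, itself from a 7,8‑epoxy‑9‑ketone.
2. Ring C (cyclobutane, C10–C11) is closed by intramolecular α'‑enolate alkylation of the C9 ketone with a C11 mesylate in a cis‑fused 6/7 bicycle.
3. Ring B (seven‑membered, C7=C8) is closed by ring‑closing metathesis of two cis arms on ring A.
4. Key union (C5–C6): γ‑selective prenylation of the carbonyl of an α'‑alkylated vinylogous thioester, then 1,3‑carbonyl transposition; conjugate reduction and Rubottom oxidation set C5 and C11.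
5. Ring A comes from (R)‑pulegone, whose methyl centre controls C4 and is erased at the end. Ring order: A (chiral pool), then B, then C.

Numbering: carbons are called by their final longipinane numbers; along the target SMILES the ring atoms are C7, C8, C9, C10, C11, C1, C2, C3, C4, C5, C6. Compounds 25–29 are 10,11‑seco (C10–C11 bond not yet made).
Assumption: epimer mixtures at C10 (steps 12–20) and C9 (steps 15–16) are carried forward, because both centres are later made planar.

## Route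

Step 1
Reactants: 1 (R)-(+)-pulegone
Product: 2 (6R)-2,2,6-trimethyl-1-oxaspiro[2.5]octan-4-one
Conditions: 30% H2O2, LiOH (cat.), MeOH, 0 → 25 °C
Reagents that add atoms: hydrogen peroxide, OO
Why: Weitz–Scheffer nucleophilic epoxidation of the enone; the new spiro centre is lost in step 2, so both diastereomers are used.

Step 2
Reactants: 2 (6R)-2,2,6-trimethyl-1-oxaspiro[2.5]octan-4-one
Product: 4 (5R)-5-methyl-2-(phenylsulfanyl)cyclohexan-1-one, via hydroxy sulfide adduct 3 (not isolated)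
Conditions: PhSNa, THF, reflux
Reagents that add atoms: sodium benzenethiolate, [Na+].[S-]c1ccccc1
Why: Thiolate opens the α,β-epoxy ketone at the α-carbon (SN2) and the β-alkoxide then loses acetone by retro-aldol cleavage, leaving C3 untouched.

Step 3
Reactants: 4 (5R)-5-methyl-2-(phenylsulfanyl)cyclohexan-1-one
Product: 6 (5R)-5-methylcyclohex-2-en-1-one, via sulfoxide 5 (not isolated)
Conditions: mCPBA (1.0 equiv), CH2Cl2, −78 °C; then CaCO3, toluene, 110 °C
Reagents that add atoms: none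
Why: Sulfide oxidation followed by thermal syn-elimination of the α-sulfinyl ketone (sulfoxide pyrolysis) can only run towards the β-CH2 and gives the conjugated enone.

Step 4
Reactants: 6 (5R)-5-methylcyclohex-2-en-1-one
Product: 7 (5S)-5-methyl-3-(phenylsulfanyl)cyclohexan-1-one
Conditions: PhSH, Et3N (cat.), CH2Cl2, 0 → 25 °C
Reagents that add atoms: benzenethiol, Sc1ccccc1
Why: Base-catalysed thia-Michael addition; the new sulfide centre becomes sp2 in step 5.

Step 5
Reactants: 7 (5S)-5-methyl-3-(phenylsulfanyl)cyclohexan-1-one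
Product: 9 (5S)-5-methyl-3-(phenylsulfanyl)cyclohex-2-en-1-one, via chloro sulfide 8 (not isolated)
Conditions: N-chlorosuccinimide, CH2Cl2, 0 °C; then Et3N, 25 °C
Reagents that add atoms: none
Why: Pummerer-type α-chlorination of the sulfide and dehydrochlorination towards the acidic α-CH2 give the vinylogous thioester, in which the two carbonyl-level carbons stay differentiated so C3 remains a defined stereocentre.

Step 6
Reactants: 9 (5S)-5-methyl-3-(phenylsulfanyl)cyclohex-2-en-1-one; 10 tert-butyl bromoacetate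
Product: 11 tert-butyl 2-[(1S,6R)-6-methyl-2-oxo-4-(phenylsulfanyl)cyclohex-3-en-1-yl]acetate
Conditions: LiN(i-Pr)2, THF, −78 °C; then 10, DMPU, −78 → −30 °C
Reagents that add atoms: none
Why: Kinetic α'-deprotonation and enolate alkylation (SN2) in the Stork–Danheiser manner; the electrophile enters trans to the adjacent C3 methyl, which sets C4.

Step 7
Reactants: 11 tert-butyl 2-[(1S,6R)-6-methyl-2-oxo-4-(phenylsulfanyl)cyclohex-3-en-1-yl]acetate; 12 prenylmagnesium chloride
Product: 14 tert-butyl 2-[(1S,6R)-6-methyl-2-(2-methylbut-3-en-2-yl)-4-oxocyclohex-2-en-1-yl]acetate, via tertiary allylic alcohol 13 (not isolated)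
Conditions: 12 (1.2 equiv), THF, −78 °C; then 1 M HCl, THF, 25 °C
Reagents that add atoms: water, O
Why: Carbonyl allylation in which the prenyl reagent adds 1,2 through its γ-carbon (six-membered SE2' transition state) to create the quaternary C6 and the C5–C6 bond, after which acid hydrolysis of the hydroxy vinyl sulfide effects the Stork–Danheiser-type 1,3-carbonyl transposition.

Step 8
Reactants: 14 tert-butyl 2-[(1S,6R)-6-methyl-2-(2-methylbut-3-en-2-yl)-4-oxocyclohex-2-en-1-yl]acetate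
Product: 15 tert-butyl 2-[(1S,2S,6R)-6-methyl-2-(2-methylbut-3-en-2-yl)-4-(triethylsilyloxy)cyclohex-3-en-1-yl]acetate
Conditions: [(Ph3P)CuH]6 (0.4 equiv), Et3SiCl (2 equiv), toluene/THF, 25 °C
Reagents that add atoms: chlorotriethylsilane, CC[Si](Cl)(CC)CC
Why: Copper hydride conjugate reduction with in-situ silylation, in which A(1,2) strain with the tert-alkyl group holds the C4 arm pseudoaxial so hydride adds to C5 from the opposite face (side chains cis) and the enol ether regiochemistry is fixed; the isolated vinyl group and the ester are not touched.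

Step 9
Reactants: 15 tert-butyl 2-[(1S,2S,6R)-6-methyl-2-(2-methylbut-3-en-2-yl)-4-(triethylsilyloxy)cyclohex-3-en-1-yl]acetate
Product: 17 tert-butyl 2-[(1S,2R,3R,6R)-6-methyl-2-(2-methylbut-3-en-2-yl)-4-oxo-3-(triethylsilyloxy)cyclohexyl]acetate, via silyloxy epoxide 16 (not isolated)
Conditions: mCPBA (1.05 equiv), NaHCO3, CH2Cl2, −20 → 0 °C
Reagents that add atoms: 3-chloroperoxybenzoic acid, OOC(=O)c1cccc(Cl)c1
Why: Rubottom oxidation in which the electron-rich silyl enol ether is epoxidised in preference to the terminal alkene, anti to the neighbouring tert-alkyl group and the axial C4 arm, and 1,4-silyl migration gives the C11 silyl ether trans to the C5 substituent.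

Step 10
Reactants: 17 tert-butyl 2-[(1S,2R,3R,6R)-6-methyl-2-(2-methylbut-3-en-2-yl)-4-oxo-3-(triethylsilyloxy)cyclohexyl]acetate
Product: 18 tert-butyl 2-[(1S,2R,3R,4S,6R)-4-hydroxy-6-methyl-2-(2-methylbut-3-en-2-yl)-3-(triethylsilyloxy)cyclohexyl]acetate
Conditions: LiBH(s-Bu)3, THF, −78 °C; then AcOH, −78 °C
Reagents that add atoms: none
Why: Bulky hydride reduction by equatorial attack away from the axial C3 methyl gives the axial C1 alcohol cis to the C11 silyl ether (this centre is oxidised again in step 26), and the cold acidic quench suppresses silyl migration.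

Step 11
Reactants: 18 tert-butyl 2-[(1S,2R,3R,4S,6R)-4-hydroxy-6-methyl-2-(2-methylbut-3-en-2-yl)-3-(triethylsilyloxy)cyclohexyl]acetate
Product: 19 tert-butyl 2-[(1S,2R,3R,4S,6R)-4-(tert-butyldimethylsilyloxy)-6-methyl-2-(2-methylbut-3-en-2-yl)-3-(triethylsilyloxy)cyclohexyl]acetate
Conditions: TBSOTf, 2,6-lutidine, CH2Cl2, −78 → 0 °C
Reagents that add atoms: tert-butyldimethylsilyl trifluoromethanesulfonate, CC(C)(C)[Si](C)(C)OS(=O)(=O)C(F)(F)F
Why: Silylation of the hindered secondary alcohol gives a TBS ether that is orthogonal to the more labile TES ether at C11.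

Step 12
Reactants: 19 tert-butyl 2-[(1S,2R,3R,4S,6R)-4-(tert-butyldimethylsilyloxy)-6-methyl-2-(2-methylbut-3-en-2-yl)-3-(triethylsilyloxy)cyclohexyl]acetate
Product: 20 tert-butyl (2RS)-2-[(1S,2R,3R,4S,6R)-4-(tert-butyldimethylsilyloxy)-6-methyl-2-(2-methylbut-3-en-2-yl)-3-(triethylsilyloxy)cyclohexyl]propanoate
Conditions: LiN(i-Pr)2, THF, −78 °C; then MeI, −78 → −40 °C
Reagents that add atoms: iodomethane, CI
Why: Ester enolate alkylation at the only acidic site installs the C15 methyl on C10, whose configuration is immaterial because it is enolised in step 21.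

Step 13
Reactants: 20 tert-butyl (2RS)-2-[(1S,2R,3R,4S,6R)-4-(tert-butyldimethylsilyloxy)-6-methyl-2-(2-methylbut-3-en-2-yl)-3-(triethylsilyloxy)cyclohexyl]propanoate
Product: 21 (2RS)-2-[(1R,2R,3R,4S,6R)-4-(tert-butyldimethylsilyloxy)-6-methyl-2-(2-methylbut-3-en-2-yl)-3-(triethylsilyloxy)cyclohexyl]propan-1-ol
Conditions: LiAlH4, THF, 0 °C
Reagents that add atoms: none
Why: Hydride reduction of the ester to the primary alcohol, which silyl ethers and the alkene tolerate.

Step 14
Reactants: 21 (2RS)-2-[(1R,2R,3R,4S,6R)-4-(tert-butyldimethylsilyloxy)-6-methyl-2-(2-methylbut-3-en-2-yl)-3-(triethylsilyloxy)cyclohexyl]propan-1-ol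
Product: 22 (2RS)-2-[(1S,2R,3R,4S,6R)-4-(tert-butyldimethylsilyloxy)-6-methyl-2-(2-methylbut-3-en-2-yl)-3-(triethylsilyloxy)cyclohexyl]propanal
Conditions: Dess–Martin periodinane, NaHCO3, CH2Cl2, 0 → 25 °C
Reagents that add atoms: none
Why: Dess–Martin oxidation of the primary alcohol to the aldehyde under buffered, non-epimerising conditions.

Step 15
Reactants: 22 (2RS)-2-[(1S,2R,3R,4S,6R)-4-(tert-butyldimethylsilyloxy)-6-methyl-2-(2-methylbut-3-en-2-yl)-3-(triethylsilyloxy)cyclohexyl]propanal; 23 vinylmagnesium bromide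
Product: 24 (3RS,4RS)-4-[(1R,2R,3R,4S,6R)-4-(tert-butyldimethylsilyloxy)-6-methyl-2-(2-methylbut-3-en-2-yl)-3-(triethylsilyloxy)cyclohexyl]pent-1-en-3-ol
Conditions: 23, THF, −78 → 0 °C
Reagents that add atoms: none
Why: Grignard 1,2-addition to the aldehyde supplies C8 and the C9 carbinol, whose configuration is irrelevant because it is oxidised in step 17.

Step 16
Reactants: 24 (3RS,4RS)-4-[(1R,2R,3R,4S,6R)-4-(tert-butyldimethylsilyloxy)-6-methyl-2-(2-methylbut-3-en-2-yl)-3-(triethylsilyloxy)cyclohexyl]pent-1-en-3-ol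
Product: 25 1-(tert-butyldimethylsilyloxy)-11-(triethylsilyloxy)-10,11-secolongipin-7-en-9-ol
Conditions: (H2IMes)(PCy3)Cl2Ru=CHPh (second-generation Grubbs catalyst, 5 mol %), toluene (5 mM), 80 °C
Reagents that add atoms: none
Why: Ring-closing metathesis between the two cis-disposed vinyl groups closes the seven-membered ring B (C7=C8) with loss of ethene.

Step 17
Reactants: 25 1-(tert-butyldimethylsilyloxy)-11-(triethylsilyloxy)-10,11-secolongipin-7-en-9-ol
Product: 26 1-(tert-butyldimethylsilyloxy)-11-(triethylsilyloxy)-10,11-secolongipin-7-en-9-one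
Conditions: Dess–Martin periodinane, NaHCO3, CH2Cl2, 25 °C
Reagents that add atoms: none
Why: Dess–Martin oxidation of the allylic alcohol gives the cycloheptenone whose only enolisable position is C10.

Step 18
Reactants: 26 1-(tert-butyldimethylsilyloxy)-11-(triethylsilyloxy)-10,11-secolongipin-7-en-9-one
Product: 27 7,8-epoxy-1-(tert-butyldimethylsilyloxy)-11-(triethylsilyloxy)-10,11-secolongipinan-9-one
Conditions: t-BuOOH, DBU, CH2Cl2, 0 → 25 °C
Reagents that add atoms: tert-butyl hydroperoxide, CC(C)(C)OO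
Why: Weitz–Scheffer nucleophilic epoxidation on the convex face of the cis-fused bicycle (the face of H-4 and H-5, away from ring A) sets the C7 oxygen configuration.

Step 19
Reactants: 27 7,8-epoxy-1-(tert-butyldimethylsilyloxy)-11-(triethylsilyloxy)-10,11-secolongipinan-9-one
Product: 28 7,8-epoxy-11-hydroxy-1-(tert-butyldimethylsilyloxy)-10,11-secolongipinan-9-one
Conditions: PPTS (cat.), MeOH/CH2Cl2, 25 °C
Reagents that add atoms: none
Why: Selective acid-catalysed methanolysis removes the TES ether while the TBS ether and the epoxy ketone survive.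

Step 20
Reactants: 28 7,8-epoxy-11-hydroxy-1-(tert-butyldimethylsilyloxy)-10,11-secolongipinan-9-one
Product: 29 7,8-epoxy-1-(tert-butyldimethylsilyloxy)-9-oxo-10,11-secolongipinan-11-yl methanesulfonate
Conditions: MsCl, Et3N, DMAP (cat.), CH2Cl2, −20 → 0 °C
Reagents that add atoms: methanesulfonyl chloride, CS(=O)(=O)Cl
Why: Sulfonylation turns the C11 alcohol into a leaving group with retention, leaving it equatorial and trans to both ring-B bonds.

Step 21
Reactants: 29 7,8-epoxy-1-(tert-butyldimethylsilyloxy)-9-oxo-10,11-secolongipinan-11-yl methanesulfonate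
Product: 30 7,8-epoxy-1-(tert-butyldimethylsilyloxy)longipinan-9-one
Conditions: KN(SiMe3)2 (1.1 equiv), THF, −78 → 0 °C
Reagents that add atoms: none
Why: Intramolecular enolate alkylation (4-exo-tet SN2) in which the only possible enolate (C10) attacks C11 anti to the equatorial mesylate with inversion, closing ring C; the quaternary C10 configuration is dictated by the ring system, both C10 epimers converge, and O-alkylation would give a bridgehead enol ether.

Step 22
Reactants: 30 7,8-epoxy-1-(tert-butyldimethylsilyloxy)longipinan-9-one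
Product: 31 1-(tert-butyldimethylsilyloxy)-7-hydroxylongipinan-9-one
Conditions: SmI2 (2.5 equiv), THF/MeOH, −90 °C
Reagents that add atoms: none
Why: SmI2 reductive cleavage of the α C–O bond of the α,β-epoxy ketone gives the β-hydroxy ketone with C7 unchanged.

Step 23
Reactants: 31 1-(tert-butyldimethylsilyloxy)-7-hydroxylongipinan-9-one; 32 (E)-2-methylbut-2-enal
Product: 33 1-(tert-butyldimethylsilyloxy)-9-hydroxylongipinan-7-yl (2E)-2-methylbut-2-enoate
Conditions: 32 (5 equiv), SmI2 (0.3 equiv), THF, −10 °C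
Reagents that add atoms: none
Why: Evans–Tishchenko reduction in which the samarium-bound hemiacetal on O7 delivers hydride intramolecularly to the C9 ketone from the face of O7, giving the trans (anti) 1,3-diol with the tiglate already on O7 and O9 free.

Step 24
Reactants: 33 1-(tert-butyldimethylsilyloxy)-9-hydroxylongipinan-7-yl (2E)-2-methylbut-2-enoate; 34 3-methylbut-2-enoyl chloride
Product: 35 1-(tert-butyldimethylsilyloxy)-9-[(3-methylbut-2-enoyl)oxy]longipinan-7-yl (2E)-2-methylbut-2-enoate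
Conditions: 34, pyridine, DMAP (cat.), CH2Cl2, 0 → 25 °C
Reagents that add atoms: none
Why: DMAP-catalysed acylation of the remaining C9 alcohol installs the senecioate without touching any stereocentre.

Step 25
Reactants: 35 1-(tert-butyldimethylsilyloxy)-9-[(3-methylbut-2-enoyl)oxy]longipinan-7-yl (2E)-2-methylbut-2-enoate
Product: 36 1-hydroxy-9-[(3-methylbut-2-enoyl)oxy]longipinan-7-yl (2E)-2-methylbut-2-enoate
Conditions: HF·pyridine, pyridine/THF, 0 → 25 °C
Reagents that add atoms: none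
Why: Fluoride-mediated desilylation frees the C1 alcohol while both enoate esters are stable.

Step 26
Reactants: 36 1-hydroxy-9-[(3-methylbut-2-enoyl)oxy]longipinan-7-yl (2E)-2-methylbut-2-enoate
Product: 37 9-[(3-methylbut-2-enoyl)oxy]-1-oxolongipinan-7-yl (2E)-2-methylbut-2-enoate
Conditions: Dess–Martin periodinane, NaHCO3, CH2Cl2, 25 °C
Reagents that add atoms: none
Why: Dess–Martin oxidation gives the C1 ketone, which cannot epimerise C11 because that carbon is a bridgehead.

Step 27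
Reactants: 37 9-[(3-methylbut-2-enoyl)oxy]-1-oxolongipinan-7-yl (2E)-2-methylbut-2-enoate
Product: 39 (4R,5S,7R,9R,10R,11R)-9-[(3-methylbut-2-enoyl)oxy]-1-oxolongipin-2-en-7-yl (2E)-2-methylbut-2-enoate, via silyl enol ether 38 (not isolated)
Conditions: TMSOTf, Et3N, CH2Cl2, 0 °C; then Pd(OAc)2 (1.1 equiv), MeCN, 25 → 40 °C
Reagents that add atoms: none
Why: Saegusa–Ito oxidation in which soft enolisation can only go towards C2 (C11 is a bridgehead) and palladium-mediated dehydrosilylation gives the Δ2 enone, erasing the C3 stereocentre.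

## Compound list

1 | (R)-(+)-pulegone, (5R)-5-methyl-2-(propan-2-ylidene)cyclohexan-1-one | C[C@@H]1CCC(=C(C)C)C(=O)C1 | starting material
2 | (6R)-2,2,6-trimethyl-1-oxaspiro[2.5]octan-4-one (pulegone oxide, both epoxide diastereomers) | C[C@@H]1CCC2(OC2(C)C)C(=O)C1 | intermediate
3 | hydroxy sulfide adduct, (5R)-2-(2-hydroxypropan-2-yl)-5-methyl-2-(phenylsulfanyl)cyclohexan-1-one (as sodium alkoxide) | C[C@@H]1CCC(Sc2ccccc2)(C(C)(C)O)C(=O)C1 | intermediate (not isolated)
4 | (5R)-5-methyl-2-(phenylsulfanyl)cyclohexan-1-one (C2 epimers) | C[C@@H]1CCC(Sc2ccccc2)C(=O)C1 | intermediate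
5 | sulfoxide, (5R)-5-methyl-2-(phenylsulfinyl)cyclohexan-1-one | C[C@@H]1CCC(S(=O)c2ccccc2)C(=O)C1 | intermediate (not isolated)
6 | (5R)-5-methylcyclohex-2-en-1-one | C[C@@H]1CC=CC(=O)C1 | intermediate
7 | (5S)-5-methyl-3-(phenylsulfanyl)cyclohexan-1-one (C3 epimers) | C[C@@H]1CC(Sc2ccccc2)CC(=O)C1 | intermediate
8 | chloro sulfide, (5S)-3-chloro-5-methyl-3-(phenylsulfanyl)cyclohexan-1-one | C[C@@H]1CC(Cl)(Sc2ccccc2)CC(=O)C1 | intermediate (not isolated)
9 | (5S)-5-methyl-3-(phenylsulfanyl)cyclohex-2-en-1-one | C[C@@H]1CC(Sc2ccccc2)=CC(=O)C1 | intermediate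
10 | tert-butyl bromoacetate | BrCC(=O)OC(C)(C)C | starting material
11 | tert-butyl 2-[(1S,6R)-6-methyl-2-oxo-4-(phenylsulfanyl)cyclohex-3-en-1-yl]acetate (methyl and acetate arm trans) | C[C@@H]1CC(Sc2ccccc2)=CC(=O)[C@H]1CC(=O)OC(C)(C)C | intermediate
12 | prenylmagnesium chloride (3-methylbut-2-en-1-ylmagnesium chloride) | CC(C)=CC[Mg]Cl | starting material
13 | tertiary allylic alcohol, tert-butyl 2-[(1S,6R)-2-hydroxy-6-methyl-2-(2-methylbut-3-en-2-yl)-4-(phenylsulfanyl)cyclohex-3-en-1-yl]acetate (carbinol epimers) | C[C@@H]1CC(Sc2ccccc2)=CC(O)(C(C)(C)C=C)[C@H]1CC(=O)OC(C)(C)C | intermediate (not isolated)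
14 | tert-butyl 2-[(1S,6R)-6-methyl-2-(2-methylbut-3-en-2-yl)-4-oxocyclohex-2-en-1-yl]acetate | C[C@@H]1CC(=O)C=C(C(C)(C)C=C)[C@H]1CC(=O)OC(C)(C)C | intermediate
15 | tert-butyl 2-[(1S,2S,6R)-6-methyl-2-(2-methylbut-3-en-2-yl)-4-(triethylsilyloxy)cyclohex-3-en-1-yl]acetate (1- and 2-substituents cis) | C[C@@H]1CC(O[Si](CC)(CC)CC)=C[C@@H](C(C)(C)C=C)[C@H]1CC(=O)OC(C)(C)C | intermediate
16 | silyloxy epoxide, the 3,4-epoxide of 15 with the oxirane oxygen trans to the 2-substituent | C[C@@H]1C[C@]2(O[Si](CC)(CC)CC)O[C@@H]2[C@@H](C(C)(C)C=C)[C@H]1CC(=O)OC(C)(C)C | intermediate (not isolated)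
17 | tert-butyl 2-[(1S,2R,3R,6R)-6-methyl-2-(2-methylbut-3-en-2-yl)-4-oxo-3-(triethylsilyloxy)cyclohexyl]acetate | C[C@@H]1CC(=O)[C@H](O[Si](CC)(CC)CC)[C@@H](C(C)(C)C=C)[C@H]1CC(=O)OC(C)(C)C | intermediate
18 | tert-butyl 2-[(1S,2R,3R,4S,6R)-4-hydroxy-6-methyl-2-(2-methylbut-3-en-2-yl)-3-(triethylsilyloxy)cyclohexyl]acetate | C[C@@H]1C[C@H](O)[C@H](O[Si](CC)(CC)CC)[C@@H](C(C)(C)C=C)[C@H]1CC(=O)OC(C)(C)C | intermediate
19 | tert-butyl 2-[(1S,2R,3R,4S,6R)-4-(tert-butyldimethylsilyloxy)-6-methyl-2-(2-methylbut-3-en-2-yl)-3-(triethylsilyloxy)cyclohexyl]acetate | C[C@@H]1C[C@H](O[Si](C)(C)C(C)(C)C)[C@H](O[Si](CC)(CC)CC)[C@@H](C(C)(C)C=C)[C@H]1CC(=O)OC(C)(C)C | intermediate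
20 | tert-butyl (2RS)-2-[(1S,2R,3R,4S,6R)-4-(tert-butyldimethylsilyloxy)-6-methyl-2-(2-methylbut-3-en-2-yl)-3-(triethylsilyloxy)cyclohexyl]propanoate | C[C@@H]1C[C@H](O[Si](C)(C)C(C)(C)C)[C@H](O[Si](CC)(CC)CC)[C@@H](C(C)(C)C=C)[C@H]1C(C)C(=O)OC(C)(C)C | intermediate
21 | (2RS)-2-[(1R,2R,3R,4S,6R)-4-(tert-butyldimethylsilyloxy)-6-methyl-2-(2-methylbut-3-en-2-yl)-3-(triethylsilyloxy)cyclohexyl]propan-1-ol | C[C@@H]1C[C@H](O[Si](C)(C)C(C)(C)C)[C@H](O[Si](CC)(CC)CC)[C@@H](C(C)(C)C=C)[C@H]1C(C)CO | intermediate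
22 | (2RS)-2-[(1S,2R,3R,4S,6R)-4-(tert-butyldimethylsilyloxy)-6-methyl-2-(2-methylbut-3-en-2-yl)-3-(triethylsilyloxy)cyclohexyl]propanal | C[C@@H]1C[C@H](O[Si](C)(C)C(C)(C)C)[C@H](O[Si](CC)(CC)CC)[C@@H](C(C)(C)C=C)[C@H]1C(C)C=O | intermediate
23 | vinylmagnesium bromide | C=C[Mg]Br | starting material
24 | (3RS,4RS)-4-[(1R,2R,3R,4S,6R)-4-(tert-butyldimethylsilyloxy)-6-methyl-2-(2-methylbut-3-en-2-yl)-3-(triethylsilyloxy)cyclohexyl]pent-1-en-3-ol | C[C@@H]1C[C@H](O[Si](C)(C)C(C)(C)C)[C@H](O[Si](CC)(CC)CC)[C@@H](C(C)(C)C=C)[C@H]1C(C)C(O)C=C | intermediate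
25 | 1-(tert-butyldimethylsilyloxy)-11-(triethylsilyloxy)-10,11-secolongipin-7-en-9-ol (H-4/H-5 cis; 11-O trans to C6; 1-O cis to 11-O; 3-methyl trans to C10; C9 and C10 epimers) | C[C@@H]1C[C@H](O[Si](C)(C)C(C)(C)C)[C@H](O[Si](CC)(CC)CC)[C@@H]2[C@H]1C(C)C(O)C=CC2(C)C | intermediate
26 | 1-(tert-butyldimethylsilyloxy)-11-(triethylsilyloxy)-10,11-secolongipin-7-en-9-one (ring stereochemistry as 25; C10 epimers) | C[C@@H]1C[C@H](O[Si](C)(C)C(C)(C)C)[C@H](O[Si](CC)(CC)CC)[C@@H]2[C@H]1C(C)C(=O)C=CC2(C)C | intermediate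
27 | 7,8-epoxy-1-(tert-butyldimethylsilyloxy)-11-(triethylsilyloxy)-10,11-secolongipinan-9-one (oxirane cis to H-4 and H-5; C10 epimers) | C[C@@H]1C[C@H](O[Si](C)(C)C(C)(C)C)[C@H](O[Si](CC)(CC)CC)[C@@H]2[C@H]1C(C)C(=O)[C@H]3O[C@H]3C2(C)C | intermediate
28 | 7,8-epoxy-11-hydroxy-1-(tert-butyldimethylsilyloxy)-10,11-secolongipinan-9-one (C10 epimers) | C[C@@H]1C[C@H](O[Si](C)(C)C(C)(C)C)[C@H](O)[C@@H]2[C@H]1C(C)C(=O)[C@H]3O[C@H]3C2(C)C | intermediate
29 | 7,8-epoxy-1-(tert-butyldimethylsilyloxy)-9-oxo-10,11-secolongipinan-11-yl methanesulfonate (C10 epimers) | C[C@@H]1C[C@H](O[Si](C)(C)C(C)(C)C)[C@H](OS(C)(=O)=O)[C@@H]2[C@H]1C(C)C(=O)[C@H]3O[C@H]3C2(C)C | intermediate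
30 | 7,8-epoxy-1-(tert-butyldimethylsilyloxy)longipinan-9-one (C4, C5, C7, C10, C11 as in 39; 1-OTBS and 3-methyl on the face of the C5 bridge) | [C@H]15O[C@@H]5C(=O)[C@@]2(C)[C@@H]3[C@@H](O[Si](C)(C)C(C)(C)C)C[C@@H](C)[C@H]2[C@@H]3C1(C)C | intermediate
31 | 1-(tert-butyldimethylsilyloxy)-7-hydroxylongipinan-9-one (stereochemistry as 30) | O[C@@H]1CC(=O)[C@@]2(C)[C@@H]3[C@@H](O[Si](C)(C)C(C)(C)C)C[C@@H](C)[C@H]2[C@@H]3C1(C)C | intermediate
32 | (E)-2-methylbut-2-enal (tiglic aldehyde) | C/C=C(\C)C=O | starting material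
33 | 1-(tert-butyldimethylsilyloxy)-9-hydroxylongipinan-7-yl (2E)-2-methylbut-2-enoate (O7 and O9 trans, as in 39) | C/C=C(\C)C(=O)O[C@@H]1C[C@@H](O)[C@@]2(C)[C@@H]3[C@@H](O[Si](C)(C)C(C)(C)C)C[C@@H](C)[C@H]2[C@@H]3C1(C)C | intermediate
34 | 3-methylbut-2-enoyl chloride (senecioyl chloride) | CC(C)=CC(=O)Cl | starting material
35 | 1-(tert-butyldimethylsilyloxy)-9-[(3-methylbut-2-enoyl)oxy]longipinan-7-yl (2E)-2-methylbut-2-enoate | C/C=C(\C)C(=O)O[C@@H]1C[C@@H](OC(=O)C=C(C)C)[C@@]2(C)[C@@H]3[C@@H](O[Si](C)(C)C(C)(C)C)C[C@@H](C)[C@H]2[C@@H]3C1(C)C | intermediate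
36 | 1-hydroxy-9-[(3-methylbut-2-enoyl)oxy]longipinan-7-yl (2E)-2-methylbut-2-enoate | C/C=C(\C)C(=O)O[C@@H]1C[C@@H](OC(=O)C=C(C)C)[C@@]2(C)[C@@H]3[C@@H](O)C[C@@H](C)[C@H]2[C@@H]3C1(C)C | intermediate
37 | 9-[(3-methylbut-2-enoyl)oxy]-1-oxolongipinan-7-yl (2E)-2-methylbut-2-enoate | C/C=C(\C)C(=O)O[C@@H]1C[C@@H](OC(=O)C=C(C)C)[C@@]2(C)[C@@H]3C(=O)C[C@@H](C)[C@H]2[C@@H]3C1(C)C | intermediate
38 | silyl enol ether, 9-[(3-methylbut-2-enoyl)oxy]-1-(trimethylsilyloxy)longipin-1-en-7-yl (2E)-2-methylbut-2-enoate | C/C=C(\C)C(=O)O[C@@H]1C[C@@H](OC(=O)C=C(C)C)[C@@]2(C)[C@@H]3C(O[Si](C)(C)C)=C[C@@H](C)[C@H]2[C@@H]3C1(C)C | intermediate (not isolated)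
39 | (4R,5S,7R,9R,10R,11R)-9-[(3-methylbut-2-enoyl)oxy]-1-oxolongipin-2-en-7-yl (2E)-2-methylbut-2-enoate | C/C=C(\C)C(=O)O[C@@H]1C[C@@H](OC(=O)C=C(C)C)[C@@]2(C)[C@@H]3C(=O)C=C(C)[C@H]2[C@@H]3C1(C)C | target

## Totals and weak points

Total step count: 27. Longest linear sequence: 27 steps, from (R)-pulegone 1; every other component is bought.

The three steps most likely to fail:

Step 8 (conjugate reduction). The β-carbon carries a tert-alkyl group, so hydride delivery is slow, and the attacked face also carries the axial C3 methyl, so facial selectivity may be only moderate. Fallback: setting out from 14, replace metal-hydride delivery by a dissolving-metal reductive silylation (Li, NH3/THF, t-BuOH 1 equiv, −78 °C; then Et3SiCl, Et3N). Here C5 is protonated axially under stereoelectronic control in the chair that keeps the tert-alkyl group equatorial and the C4 arm axial, and the regiodefined lithium enolate is trapped to give 15 again, where the route continues. This detour makes no new compound (F0).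

Step 21 (cyclobutane closure on the epoxy ketone). The α'-enolate must form next to an oxirane and then make a strained four-membered ring at a hindered secondary carbon. Fallback: setting out from 26, close the ring before any oxygen is placed on C7. PPTS in MeOH removes the TES group to give the 11-hydroxy enone F1; MsCl/Et3N gives the enone mesylate F2; KN(SiMe3)2 in THF, through the only possible (cross-conjugated) enolate, gives the tricyclic enone F3. Because the two faces of F3 at C7 are nearly equivalent, the C7 oxygen is then introduced under reagent control: CuCl/NaOt-Bu with a chiral Josiphos-type bisphosphine, B2pin2 and MeOH give the β-boryl ketone F4 (ligand enantiomer chosen for boron anti to C11), and NaBO3 oxidation with retention gives 31, where the route is rejoined (steps 18–22 are bypassed).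

Step 23 (Evans–Tishchenko with an enal). Hemiacetal formation and hydride transfer are slower with a conjugated, hindered aldehyde, and acyl migration or elimination to the enone can compete. Fallback: setting out from 31, separate reduction and acylation. Me4NBH(OAc)3 in MeCN/AcOH at −20 °C (hydroxyl-directed, intramolecular hydride delivery) gives the trans-7,9-diol F5. Then 3-methylbut-2-enoyl chloride (1.05 equiv) with pyridine at −20 °C acylates the less hindered C9 hydroxyl (next to the tied-back cyclobutane carbon) to give the 9-monosenecioate F6. Finally (E)-2-methylbut-2-enoyl chloride with pyridine/DMAP at 40 °C esterifies O7 to give 35, where the route continues.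

Further compounds
F0 | step 8 | none | none
F1 | step 21 | 11-hydroxy-1-(tert-butyldimethylsilyloxy)-10,11-secolongipin-7-en-9-one | C[C@@H]1C[C@H](O[Si](C)(C)C(C)(C)C)[C@H](O)[C@@H]2[C@H]1C(C)C(=O)C=CC2(C)C
F2 | step 21 | 1-(tert-butyldimethylsilyloxy)-9-oxo-10,11-secolongipin-7-en-11-yl methanesulfonate | C[C@@H]1C[C@H](O[Si](C)(C)C(C)(C)C)[C@H](OS(C)(=O)=O)[C@@H]2[C@H]1C(C)C(=O)C=CC2(C)C
F3 | step 21 | 1-(tert-butyldimethylsilyloxy)longipin-7-en-9-one | C1=CC(=O)[C@@]2(C)[C@@H]3[C@@H](O[Si](C)(C)C(C)(C)C)C[C@@H](C)[C@H]2[C@@H]3C1(C)C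
F4 | step 21 | 1-(tert-butyldimethylsilyloxy)-7-(4,4,5,5-tetramethyl-1,3,2-dioxaborolan-2-yl)longipinan-9-one | CC4(C)OB(OC4(C)C)[C@@H]1CC(=O)[C@@]2(C)[C@@H]3[C@@H](O[Si](C)(C)C(C)(C)C)C[C@@H](C)[C@H]2[C@@H]3C1(C)C
F5 | step 23 | 1-(tert-butyldimethylsilyloxy)longipinane-7,9-diol (trans diol, configuration as in 39) | O[C@@H]1C[C@@H](O)[C@@]2(C)[C@@H]3[C@@H](O[Si](C)(C)C(C)(C)C)C[C@@H](C)[C@H]2[C@@H]3C1(C)C
F6 | step 23 | 1-(tert-butyldimethylsilyloxy)-7-hydroxylongipinan-9-yl 3-methylbut-2-enoate | O[C@@H]1C[C@@H](OC(=O)C=C(C)C)[C@@]2(C)[C@@H]3[C@@H](O[Si](C)(C)C(C)(C)C)C[C@@H](C)[C@H]2[C@@H]3C1(C)C
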